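The data come from a simulation with constants of no real substance.

Green and blue differ 1.49-fold in X, yet green at 40.0 min holds 36.8% of its Q as E, G and J, and blue at 0.667 h holds 37.3%.

| setting | green | blue | flask |
|---|---|---|---|
| Q | 0.54 M | 0.54 M | 0.54 M |
| X | 0.702 M | 0.47 M | 0.702 M |
| Z | 14 mM | 14 mM | 14 mM |
| remark | the very flask that is asked about, followed so far | run made earlier |  |
| time |  |  | 4.0 h |

green run (percent of the Q charged)

| time / min | E / % | G / % | J / % |
|---|---|---|---|
| 3.00 | 0.6 | 0.8 | 3.3 |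
| 10.0 | 0.7 | 0 | 12.3 |
| 15.0 | 1.1 | 0.9 | 16.0 |
| 25.0 | 2.2 | 0.2 | 22.9 |
| 40.0 | 5.6 | 0 | 31.2 |
| 50.0 | 6.0 | 0.9 | 35.3 |

blue run (percent of the Q charged)

| time / h | E / % | G / % | J / % |
|---|---|---|---|
| 0.667 | 4.6 | 0.3 | 32.4 |
| 1.33 | 11.6 | 1.3 | 42.5 |
| 2.00 | 17.0 | 3.2 | 41.7 |
| 2.50 | 20.7 | 3.1 | 37.1 |
| 3.00 | 24.4 | 4.5 | 35.0 |
| 4.00 | 29.7 | 7.5 | 27.3 |

(standard deviation of a reading: 0.5 percentage points)

1. concentration of E at 4.0 h, in M
2. concentration of G at 4.0 h, in M
3. concentration of J at 4.0 h, in M
4. concentration of Q at 4.0 h, in M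
5. concentration of X at 4.0 h, in M

- on the list of suspects stand: E + Z <-> G + Z; X + L -> Z + E; Z + J <-> L; J -> D; Q + Z -> Z + J

1. The early loss of Q thus shows no X within the scatter, and the suspect that consumes Q, Q + Z → Z + J, holds Z instead. If Z holds near its charge, Q + Z → Z + J is pseudo-first-order, and the fraction of Q left is exp(−kt). Call k the Q clock.

2. Lower bound on k: the green sum omits D, so the readings put the loss of Q at 36.8% or more. That gives k of at least 0.688 /h, and at most 6.38% of Q left in green at 4.0 h, provided Z keeps its early level.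

3. Upper bound on k: blue at 4.00 h leaves 35.5% unaccounted, which covers Q, D and L. Its J readings stay at or above 27.3% after 0.667 h, so the readings give J → D a rate constant of no more than 0.390 /h. Green at 15.0 min then has lost at most 19.6% by its readings, with L set aside. So k is at most 0.871 /h, and at least 3.07% of Q is left in green.

4. My own reckoning takes the midpoint, the Q clock 0.779 /h, so green keeps 4.43% of its Q.

5. The forecast gives E 0.184 M, G 0.048 M, J 0.124 M, Q 0.025 M and X 0.47 M, on the ground that “Early J growth gives Q loss of about 0.75–0.8 per hour”. Its Q is 4.63% of the charge, a little above my figure and inside the bracket.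

The simulated green flask gives E 0.186 M, G 0.0530 M, J 0.119 M, Q 0.0287 M and X 0.463 M.

    E + Z ⇌ G + Z, rate k1*[Z]*[E] forward; the back reaction follows from the equilibrium constant (K = 1.80, k = 10.7 /M/h)
    X + L → Z + E (k = 156 /M/h)
    Z + J ⇌ L (K = 0.645 /M, k = 49.2 /M/h)
    J → D (k = 0.227 /h)
    Q + Z → Z + J (k = 55.0 /M/h)

Green keeps 5.3% of its Q at 4.0 h, inside the bracket. The half-life of Q in green by Q + Z → Z + J stands at 0.94 h at that time, short against 4.0 h, while the clock gives 0.890 h, and Z stands at 96.2% of its charge. With 0.035 M of Z, the clock scaled by the Z charge gives 0.0412% of Q left at 4.0 h, and that flask holds 0.0611%.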